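## The problem

The target is a (2R,3R)-2-aryl-3-methoxychroman-4-one. Ring A (5,6-dihydroxy-7-methoxy) is fused through C4a–C8a to the pyranone ring C, which carries ring B (2,3-dihydroxy-4-methoxyphenyl) at C2 and a methoxy group at C3. The only stereocentres are C2 and C3, adjacent and trans. C3 is alpha to the C4 carbonyl and C2 is a benzylic, oxygen-bearing carbon beta to it, so base can epimerise C3 or expel the O1 phenoxide to an achiral 2-methoxychalcone, and acid can ionise the C2–O1 bond. C3 can control C2, because an invertive closure of O1–C2 turns a syn open-chain pair into the trans ring and trans is also the more stable isomer. C2 gives no dependable hold on C3, so the C3 methoxy centre has to be set with absolute control. The four phenols (a catechol on ring B and a 5,6-diol para to O1 on ring A) are easily oxidised and should be freed last, without loss of the methyl ethers at C3, C7 and C4'; this also means the C5 and C7 oxygens, both neighbours of C6–O, must be told apart. The enabling feature is that O1–C2 and C3–OMe form a vicinal diol monomethyl ether attached to ring B. The C2–C3 bond can therefore be made from the formyl carbon of a ring B aldehyde and a gamma-methoxyallyl nucleophile before ring A and the carbonyl exist, with C4 carried as a vinyl carbon. In addition, ring A is a 3,4,5-trioxygenated phenol whose two ortho positions are equivalent, so C4a can be attached without a regiochemical question.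

## Retrosynthesis

**Unmasking (23 from 22).** The last cut removes three O–benzyl bonds (C6, C2', C3') and the O5–methyl bond of chromanone 22. The C5 methyl ether is the only one peri to the C4 carbonyl, so a chelating Lewis acid (BCl3) can take it off together with the benzyl groups. Hydrogenolysis alone would leave O5 methylated. Compound 22 is fully protected and not air-sensitive, and the forward step must spare the methyl ethers at C3, C7 and C4'.

**Ring C (22 from 21).** The O1–C2 bond is cut. The neighbouring options are weaker: closing O1–C8a by aromatic substitution would need an electron-poor ring A, and closing by oxa-Michael addition to a chalcone would erase C3. An intramolecular Mitsunobu etherification of hydroxy ketone 21 inverts C2, so the syn relationship in 21 becomes the trans relationship in 22. The forward reaction must displace faster than it eliminates.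

**Joining the halves (21 from 20, 19, then 11 and 17).** Phenol 21 comes from ketone 20 by loss of the methoxymethyl and silyl groups, and 20 from carbinol 19 by oxidation. Cutting C4–C4a in 19 gives aldehyde 11 and aryl bromide 17, joined through aryllithium 18. An acylation of the free ring A phenol was rejected, since an alpha-alkoxy acylium ion loses carbon monoxide and epimerises. This cut divides the molecule into two fragments of similar size, each without the sensitive beta-aryloxy ketone.

**Ring A fragment (17 from 16, 15, 13, 12).** Bromide 17 arises by bromination of methoxymethyl ether 16, made from phenol 15. Phenol 15 comes from benzyl ether 13 of syringaldehyde 12 by a Dakin-type oxidation, which turns the formyl carbon into the future C8a–O. The symmetry of 16 makes the two free ring positions identical, so no regiochemistry has to be controlled.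

**C4 from a vinyl group (11 from 9 and 8).** The aldehyde carbon of 11 is uncovered by oxidative cleavage of the terminal alkene of silyl ether 9, the protected form of alcohol 8. Carrying C4 as a vinyl group keeps an epimerisable carbonyl away from C3 until both stereocentres are in place.

**C2–C3 (8 from 2 and 6).** The central cut divides 8 into ring B aldehyde 2 and (Z)-gamma-methoxyallyl boronate 6. Against an aldol or a diketone reduction, this cut offers a single electrophile, a closed transition state that fixes the syn relationship, and a catalyst-controlled face. Both partners are achiral and two or fewer steps from catalogue compounds.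

**Fragments (2 from 1; 6 from 3).** Aldehyde 2 is the bis-benzyl ether of 2,3-dihydroxy-4-methoxybenzaldehyde 1. Boronate 6 is made from allyl methyl ether 3 by lithiation (allyllithium 4), borylation (ate complex 5) and protonolysis.

## Roads not taken

**Alternative 1:** Ring A is dismantled by cutting C4a–C5. The stereocentres would sit on a dihydropyranone with a tricarbonyl side chain, methyl 2-(benzyloxy)-4-{(2R,3R)-2-[2,3-bis(benzyloxy)-4-methoxyphenyl]-3-methoxy-4-oxo-3,4-dihydro-2H-pyran-6-yl}-3-oxobutanoate A1. Mild base would form the extended enolate, the pyranone carbon that becomes C4a would attack the ester carbonyl, and enolisation would give the aromatic ring of (2R,3R)-6-(benzyloxy)-2-[2,3-bis(benzyloxy)-4-methoxyphenyl]-5,7-dihydroxy-3-methoxychroman-4-one A2.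
- Merits: ring A appears with its oxygens already differentiated. The chelated 5-OH and the free 7-OH allow selective 7-O-methylation, and a final hydrogenolysis would finish the synthesis. This is better than the chosen plan at the end, which depends on a chelation-controlled BCl3 demethylation.
- Weak points: both stereocentres must survive the base that folds the chain. C3–H is alpha to the carbonyl and O1 is a beta leaving group, so the same enolate chemistry can epimerise C3 or open the ring. A1 also needs its own asymmetric construction of a trans-2,3-disubstituted dihydropyranone and a laborious side chain that can cyclise in other aldol modes.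
- Comparison: the chosen plan offsets the regiochemical advantage with the symmetric syringaldehyde-derived ring A piece, and its stereocentres never meet base after they are formed.

**Alternative 2:** The cut removes C2–H and C3–O from an achiral flav-2-ene, 6-(benzyloxy)-2-[2,3-bis(benzyloxy)-4-methoxyphenyl]-5,7-dimethoxy-4H-chromene A3. Monoisopinocampheylborane would add hydrogen to C2 and boron to C3 from one face, and oxidation would give (2R,3S)-trans-6-(benzyloxy)-2-[2,3-bis(benzyloxy)-4-methoxyphenyl]-5,7-dimethoxychroman-3-ol A4.
- Merits: both stereocentres come in one step from an achiral substrate. The trans relationship follows directly from syn addition, so no inverting ring closure is needed. In these respects it is more economical than the chosen plan.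
- Weak points: A4 lacks the C4 carbonyl. After O-methylation, a benzylic oxidation at C4 would have to work beside the C2 benzylic ether position and three benzyl ethers on very electron-rich rings. The enol ether A3 is acid-labile and can isomerise, and the facial selectivity of the borane on a trisubstituted aryl enol ether is not assured.
- Comparison: the chosen plan carries C4 at a latent carbonyl oxidation level from the start and needs no C–H oxidation. It pays for this with a longer sequence between the stereo-defining step and ring closure.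

**Alternative 3:** The cut is the C2–H bond of a racemic, rapidly epimerising diketone, 1-[3-(benzyloxy)-2,4-dimethoxy-6-(methoxymethoxy)phenyl]-3-[2,3-bis(benzyloxy)-4-methoxyphenyl]-2-methoxypropane-1,3-dione A5. Transfer hydrogenation with RuCl(p-cymene)(TsDPEN) and HCO2H/Et3N would reduce only the ring B ketone under dynamic kinetic resolution to give (2R,3S)-syn-1-[3-(benzyloxy)-2,4-dimethoxy-6-(methoxymethoxy)phenyl]-3-[2,3-bis(benzyloxy)-4-methoxyphenyl]-3-hydroxy-2-methoxypropan-1-one A6.
- Merits: the whole carbon skeleton is assembled before any stereocentre exists, and the stereo-defining step is catalytic in metal. A6 is one deprotection away from compound 21, so this road would save roughly four steps (silylation, alkene cleavage, aryllithium addition, oxidation). On step economy it is the stronger plan.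
- Weak points: the outcome rests on rate differences. The catalyst must choose the ring B ketone, which is itself ortho-substituted and electron-rich and therefore a poor hydride acceptor, over the ring A ketone. It must also reduce faster than retro-Claisen cleavage of the 2-alkoxy-1,3-diketone in the amine/formic acid medium and must not continue to the diol. Diaryl 2-alkoxy-1,3-diketones of this substitution are not established substrates for the method.
- Comparison: the chosen plan is longer but more certain. It has one electrophile, a syn relationship enforced by a cyclic transition state, and no stage at which a stereocentre lies between two carbonyl groups.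

Key step: step 3

Assumption: the (R)-enantiomer of the phosphoric acid is taken to open the Re face of aldehyde 2, as it does for the parent allyl and crotyl boronates with benzaldehydes. The configuration of 8 would be checked before proceeding, and the (S)-acid used if the sense is reversed. Atom labels C2, C3, C4 and so on refer to flavanone numbering.

## Route

Step 1
Reactants: 1 2,3-dihydroxy-4-methoxybenzaldehyde
Product: 2 2,3-bis(benzyloxy)-4-methoxybenzaldehyde
Conditions: BnBr (2.5 equiv), K2CO3, DMF, 60 °C
Reagents that add atoms: benzyl bromide, BrCc1ccccc1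
Why: Williamson ether synthesis; excess bromide in a polar aprotic solvent should also alkylate the phenol that is hydrogen-bonded to the formyl group.

Step 2
Reactants: 3 allyl methyl ether
Product: 6 (Z)-2-(3-methoxyallyl)-4,4,5,5-tetramethyl-1,3,2-dioxaborolane, via (Z)-3-methoxyallyllithium 4 (not isolated), via lithium (Z)-isopropoxy(3-methoxyallyl)(pinacolato)borate 5 (not isolated)
Conditions: s-BuLi, THF, −78 °C; iPrOBpin, −78 °C; HCl (2 M in Et2O, 1.0 equiv), −78 °C → rt
Reagents that add atoms: 2-isopropoxy-4,4,5,5-tetramethyl-1,3,2-dioxaborolane, CC(C)OB1OC(C)(C)C(C)(C)O1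
Why: Alpha-lithiation of the allyl ether gives an oxygen-chelated allyllithium of Z geometry, which is borylated at the carbon remote from oxygen. Protonolysis of the ate complex should release the Z boronate, a known class of gamma-alkoxyallyl reagents.

Step 3
Reactants: 2 2,3-bis(benzyloxy)-4-methoxybenzaldehyde; 6 (Z)-2-(3-methoxyallyl)-4,4,5,5-tetramethyl-1,3,2-dioxaborolane
Product: 8 (1S,2S)-1-[2,3-bis(benzyloxy)-4-methoxyphenyl]-2-methoxybut-3-en-1-ol, via O-pinacolboryl ether of the adduct 7 (not isolated)
Conditions: (R)-3,3'-bis(2,4,6-triisopropylphenyl)-1,1'-binaphthyl-2,2'-diyl hydrogen phosphate [(R)-TRIP, 10 mol %], 6 (1.5 equiv), 4 Å MS, toluene, −30 °C; then aq. NaHCO3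
Reagents that add atoms: none
Why: This is an allylboration of an aldehyde under chiral Brønsted acid catalysis; the closest known reaction type is the phosphoric acid-catalysed addition of allyl, crotyl and gamma-alkoxyallyl pinacol boronates to aromatic aldehydes. The aldehyde oxygen binds boron and the gamma-carbon of 6 attacks the formyl carbon through a closed six-membered chair, forming the C2–C3 bond with allylic transposition; no ring of the target is closed. In this chair the aryl group of 2 lies equatorial and the Z-methoxy group is forced axial, so the C3 centre is fixed syn to C2 by the double-bond geometry of 6. The absolute configuration at the carbinol carbon C2 is set by the catalyst, whose P–OH binds a boronate oxygen and whose P=O contacts the formyl hydrogen, so that the triisopropylphenyl walls leave only the Re face of 2 open. The step needs enantiofacial selectivity, syn over anti selectivity and gamma over alpha attack; the last two are inherent in the cyclic transition state. The first should hold because the electron-rich, ortho-substituted aldehyde reacts only slowly without acid at −30 °C, leaving the catalysed path dominant. Molecular sieves keep water from the enol ether, and the mild aqueous work-up cleaves the O–B bond of 7.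

Step 4
Reactants: 8 (1S,2S)-1-[2,3-bis(benzyloxy)-4-methoxyphenyl]-2-methoxybut-3-en-1-ol
Product: 9 tert-butyl{[(1S,2S)-1-[2,3-bis(benzyloxy)-4-methoxyphenyl]-2-methoxybut-3-en-1-yl]oxy}dimethylsilane
Conditions: TBSOTf, 2,6-lutidine, CH2Cl2, −78 → 0 °C
Reagents that add atoms: tert-butyldimethylsilyl trifluoromethanesulfonate, CC(C)(C)[Si](C)(C)OS(=O)(=O)C(F)(F)F
Why: Silyl ether formation; the triflate with a hindered base silylates crowded secondary benzylic alcohols without touching the stereocentres.

Step 5
Reactants: 9 tert-butyl{[(1S,2S)-1-[2,3-bis(benzyloxy)-4-methoxyphenyl]-2-methoxybut-3-en-1-yl]oxy}dimethylsilane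
Product: 11 (2R,3S)-3-[2,3-bis(benzyloxy)-4-methoxyphenyl]-3-[(tert-butyldimethylsilyl)oxy]-2-methoxypropanal, via vicinal diol 10 (not isolated)
Conditions: OsO4 (2 mol %), NaIO4 (4 equiv), 2,6-lutidine, dioxane–H2O 3:1, rt; crude product used directly
Reagents that add atoms: osmium tetroxide, O=[Os](=O)(=O)=O (oxygen carrier); sodium periodate, [Na+].[O-]I(=O)(=O)=O (terminal oxygen source)
Why: Lemieux–Johnson oxidative cleavage (dihydroxylation, then periodate glycol cleavage) is chosen over ozonolysis because ozone would attack the trialkoxyarene. The lutidine buffer limits over-oxidation and epimerisation of the alpha-methoxy aldehyde.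

Step 6
Reactants: 12 syringaldehyde (4-hydroxy-3,5-dimethoxybenzaldehyde)
Product: 13 4-(benzyloxy)-3,5-dimethoxybenzaldehyde
Conditions: BnBr, K2CO3, DMF, 60 °C
Reagents that add atoms: benzyl bromide, BrCc1ccccc1
Why: Williamson ether synthesis on a single hindered phenol; the benzyl group protects the future C6 oxygen through the organolithium chemistry.

Step 7
Reactants: 13 4-(benzyloxy)-3,5-dimethoxybenzaldehyde
Product: 15 4-(benzyloxy)-3,5-dimethoxyphenol, via 4-(benzyloxy)-3,5-dimethoxyphenyl formate 14 (not isolated)
Conditions: mCPBA, CH2Cl2, rt; then K2CO3 (cat.), MeOH, rt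
Reagents that add atoms: 3-chloroperbenzoic acid, O=C(OO)c1cccc(Cl)c1
Why: Dakin-type sequence: Baeyer–Villiger oxidation of the electron-rich benzaldehyde, in which the para-alkoxyaryl group migrates, gives the formate, and methanolysis frees the phenol.

Step 8
Reactants: 15 4-(benzyloxy)-3,5-dimethoxyphenol
Product: 16 2-(benzyloxy)-1,3-dimethoxy-5-(methoxymethoxy)benzene
Conditions: MOMCl, iPr2NEt, CH2Cl2, 0 °C → rt
Reagents that add atoms: chloromethyl methyl ether, COCCl
Why: Acetal protection of the phenol; the methoxymethyl ether withstands organolithium reagents, stabilises the neighbouring aryllithium by chelation, and protects the hydroquinone-type phenol from oxidation during bromination.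

Step 9
Reactants: 16 2-(benzyloxy)-1,3-dimethoxy-5-(methoxymethoxy)benzene
Product: 17 2-(benzyloxy)-4-bromo-1,3-dimethoxy-5-(methoxymethoxy)benzene
Conditions: NBS (1.0 equiv), MeCN, 0 °C
Reagents that add atoms: N-bromosuccinimide, O=C1CCC(=O)N1Br
Why: Electrophilic aromatic bromination; the two free positions are equivalent by symmetry and strongly activated, and one equivalent of reagent should stop at the monobromide.

Step 10
Reactants: 17 2-(benzyloxy)-4-bromo-1,3-dimethoxy-5-(methoxymethoxy)benzene; 11 (2R,3S)-3-[2,3-bis(benzyloxy)-4-methoxyphenyl]-3-[(tert-butyldimethylsilyl)oxy]-2-methoxypropanal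
Product: 19 (2S,3S)-3-[2,3-bis(benzyloxy)-4-methoxyphenyl]-1-[3-(benzyloxy)-2,4-dimethoxy-6-(methoxymethoxy)phenyl]-3-[(tert-butyldimethylsilyl)oxy]-2-methoxypropan-1-ol (both C1 epimers), via [3-(benzyloxy)-2,4-dimethoxy-6-(methoxymethoxy)phenyl]lithium 18 (not isolated)
Conditions: 17 (1.3 equiv), n-BuLi, THF, −78 °C; then 11, −78 °C; then H2O
Reagents that add atoms: none
Why: Bromine–lithium exchange followed by 1,2-addition of the chelation-stabilised aryllithium to the aldehyde forms C4–C4a. The new carbinol centre is of no consequence because it is oxidised in the next step, and the low temperature disfavours enolisation.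

Step 11
Reactants: 19 (2S,3S)-3-[2,3-bis(benzyloxy)-4-methoxyphenyl]-1-[3-(benzyloxy)-2,4-dimethoxy-6-(methoxymethoxy)phenyl]-3-[(tert-butyldimethylsilyl)oxy]-2-methoxypropan-1-ol
Product: 20 (2R,3S)-3-[2,3-bis(benzyloxy)-4-methoxyphenyl]-1-[3-(benzyloxy)-2,4-dimethoxy-6-(methoxymethoxy)phenyl]-3-[(tert-butyldimethylsilyl)oxy]-2-methoxypropan-1-one
Conditions: Dess–Martin periodinane, CH2Cl2, 0 °C → rt
Reagents that add atoms: none
Why: Dess–Martin oxidation of a hindered benzylic alcohol under near-neutral conditions, which should leave the alpha-methoxy stereocentre and the beta-silyloxy group untouched; both C1 epimers converge on one ketone.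

Step 12
Reactants: 20 (2R,3S)-3-[2,3-bis(benzyloxy)-4-methoxyphenyl]-1-[3-(benzyloxy)-2,4-dimethoxy-6-(methoxymethoxy)phenyl]-3-[(tert-butyldimethylsilyl)oxy]-2-methoxypropan-1-one
Product: 21 (2R,3S)-3-[2,3-bis(benzyloxy)-4-methoxyphenyl]-1-[3-(benzyloxy)-6-hydroxy-2,4-dimethoxyphenyl]-3-hydroxy-2-methoxypropan-1-one
Conditions: HCl (1.25 M in MeOH), THF, 0 °C → rt, stopped at full conversion
Reagents that add atoms: none
Why: Acid-catalysed solvolysis of the aryl acetal and the silyl ether in one operation. The methoxymethyl group ortho to the ketone is labile, and the inductive pull of the C3 methoxy and C4 carbonyl groups should retard ionisation at C2 at this temperature.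

Step 13
Reactants: 21 (2R,3S)-3-[2,3-bis(benzyloxy)-4-methoxyphenyl]-1-[3-(benzyloxy)-6-hydroxy-2,4-dimethoxyphenyl]-3-hydroxy-2-methoxypropan-1-one
Product: 22 (2R,3R)-6-(benzyloxy)-2-[2,3-bis(benzyloxy)-4-methoxyphenyl]-3,5,7-trimethoxychroman-4-one
Conditions: PPh3, DIAD, THF, 0 °C → rt
Reagents that add atoms: none
Why: Intramolecular Mitsunobu etherification: the ketone-bonded phenol displaces the oxyphosphonium group at C2 in a 6-exo-tet closure with inversion. The syn pair of 21 thus becomes the 2,3-trans ring with C2 in the R configuration, while C3 is untouched.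

Step 14
Reactants: 22 (2R,3R)-6-(benzyloxy)-2-[2,3-bis(benzyloxy)-4-methoxyphenyl]-3,5,7-trimethoxychroman-4-one
Product: 23 (2R,3R)-2-(2,3-dihydroxy-4-methoxyphenyl)-5,6-dihydroxy-3,7-dimethoxychroman-4-one
Conditions: BCl3 (1 M in CH2Cl2, 8 equiv), pentamethylbenzene (9 equiv), CH2Cl2, −78 → 0 °C; then MeOH, H2O
Reagents that add atoms: none
Why: Lewis-acid debenzylation of aryl benzyl ethers with a non-basic cation scavenger, combined with chelation-directed cleavage of the methyl ether peri to the C4 carbonyl. The methyl ethers at C3, C7 and C4' lack this six-membered chelate and should remain at 0 °C.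

## Compound list

1 | 2,3-dihydroxy-4-methoxybenzaldehyde | COc1ccc(C=O)c(O)c1O | starting material
2 | 2,3-bis(benzyloxy)-4-methoxybenzaldehyde | COc1ccc(C=O)c(OCc2ccccc2)c1OCc1ccccc1 | intermediate
3 | allyl methyl ether (3-methoxyprop-1-ene) | C=CCOC | starting material
4 | (Z)-3-methoxyallyllithium | CO/C=C\C[Li] | intermediate
5 | lithium (Z)-isopropoxy(3-methoxyallyl)(pinacolato)borate | [Li+].CO/C=C\C[B-]1(OC(C)C)OC(C)(C)C(C)(C)O1 | intermediate
6 | (Z)-2-(3-methoxyallyl)-4,4,5,5-tetramethyl-1,3,2-dioxaborolane | CO/C=C\CB1OC(C)(C)C(C)(C)O1 | intermediate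
7 | 2-{[(1S,2S)-1-[2,3-bis(benzyloxy)-4-methoxyphenyl]-2-methoxybut-3-en-1-yl]oxy}-4,4,5,5-tetramethyl-1,3,2-dioxaborolane | COc1ccc([C@H](OB2OC(C)(C)C(C)(C)O2)[C@@H](OC)C=C)c(OCc2ccccc2)c1OCc1ccccc1 | intermediate
8 | (1S,2S)-1-[2,3-bis(benzyloxy)-4-methoxyphenyl]-2-methoxybut-3-en-1-ol | COc1ccc([C@H](O)[C@@H](OC)C=C)c(OCc2ccccc2)c1OCc1ccccc1 | intermediate
9 | tert-butyl{[(1S,2S)-1-[2,3-bis(benzyloxy)-4-methoxyphenyl]-2-methoxybut-3-en-1-yl]oxy}dimethylsilane | COc1ccc([C@H](O[Si](C)(C)C(C)(C)C)[C@@H](OC)C=C)c(OCc2ccccc2)c1OCc1ccccc1 | intermediate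
10 | (3S,4S)-4-[2,3-bis(benzyloxy)-4-methoxyphenyl]-4-[(tert-butyldimethylsilyl)oxy]-3-methoxybutane-1,2-diol (both C2 epimers) | COc1ccc([C@H](O[Si](C)(C)C(C)(C)C)[C@@H](OC)C(O)CO)c(OCc2ccccc2)c1OCc1ccccc1 | intermediate
11 | (2R,3S)-3-[2,3-bis(benzyloxy)-4-methoxyphenyl]-3-[(tert-butyldimethylsilyl)oxy]-2-methoxypropanal | COc1ccc([C@H](O[Si](C)(C)C(C)(C)C)[C@@H](OC)C=O)c(OCc2ccccc2)c1OCc1ccccc1 | intermediate
12 | syringaldehyde (4-hydroxy-3,5-dimethoxybenzaldehyde) | COc1cc(C=O)cc(OC)c1O | starting material
13 | 4-(benzyloxy)-3,5-dimethoxybenzaldehyde | COc1cc(C=O)cc(OC)c1OCc1ccccc1 | intermediate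
14 | 4-(benzyloxy)-3,5-dimethoxyphenyl formate | COc1cc(OC=O)cc(OC)c1OCc1ccccc1 | intermediate
15 | 4-(benzyloxy)-3,5-dimethoxyphenol | COc1cc(O)cc(OC)c1OCc1ccccc1 | intermediate
16 | 2-(benzyloxy)-1,3-dimethoxy-5-(methoxymethoxy)benzene | COCOc1cc(OC)c(OCc2ccccc2)c(OC)c1 | intermediate
17 | 2-(benzyloxy)-4-bromo-1,3-dimethoxy-5-(methoxymethoxy)benzene | COCOc1cc(OC)c(OCc2ccccc2)c(OC)c1Br | intermediate
18 | [3-(benzyloxy)-2,4-dimethoxy-6-(methoxymethoxy)phenyl]lithium | COCOc1cc(OC)c(OCc2ccccc2)c(OC)c1[Li] | intermediate
19 | (2S,3S)-3-[2,3-bis(benzyloxy)-4-methoxyphenyl]-1-[3-(benzyloxy)-2,4-dimethoxy-6-(methoxymethoxy)phenyl]-3-[(tert-butyldimethylsilyl)oxy]-2-methoxypropan-1-ol (both C1 epimers) | COCOc1cc(OC)c(OCc2ccccc2)c(OC)c1C(O)[C@H](OC)[C@@H](O[Si](C)(C)C(C)(C)C)c1ccc(OC)c(OCc2ccccc2)c1OCc1ccccc1 | intermediate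
20 | (2R,3S)-3-[2,3-bis(benzyloxy)-4-methoxyphenyl]-1-[3-(benzyloxy)-2,4-dimethoxy-6-(methoxymethoxy)phenyl]-3-[(tert-butyldimethylsilyl)oxy]-2-methoxypropan-1-one | COCOc1cc(OC)c(OCc2ccccc2)c(OC)c1C(=O)[C@H](OC)[C@@H](O[Si](C)(C)C(C)(C)C)c1ccc(OC)c(OCc2ccccc2)c1OCc1ccccc1 | intermediate
21 | (2R,3S)-3-[2,3-bis(benzyloxy)-4-methoxyphenyl]-1-[3-(benzyloxy)-6-hydroxy-2,4-dimethoxyphenyl]-3-hydroxy-2-methoxypropan-1-one | Oc1cc(OC)c(OCc2ccccc2)c(OC)c1C(=O)[C@H](OC)[C@@H](O)c1ccc(OC)c(OCc2ccccc2)c1OCc1ccccc1 | intermediate
22 | (2R,3R)-6-(benzyloxy)-2-[2,3-bis(benzyloxy)-4-methoxyphenyl]-3,5,7-trimethoxychroman-4-one | COc1ccc([C@H]2Oc3cc(OC)c(OCc4ccccc4)c(OC)c3C(=O)[C@@H]2OC)c(OCc2ccccc2)c1OCc1ccccc1 | intermediate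
23 | (2R,3R)-2-(2,3-dihydroxy-4-methoxyphenyl)-5,6-dihydroxy-3,7-dimethoxychroman-4-one | COc1ccc([C@H]2Oc3cc(OC)c(O)c(O)c3C(=O)[C@@H]2OC)c(O)c1O | target

## Step count and risks

Total: 14 steps. Longest linear sequence: 9 steps (steps 1, 3, 4, 5, 10, 11, 12, 13, 14 from compound 1; the ring A branch through steps 6–9 and 10–14 is equally long).

**Step 3 (key step).** The catalysed addition to an electron-rich, ortho-substituted aldehyde may be slow. Uncatalysed racemic addition, or acid-promoted isomerisation or hydrolysis of the enol ether, could then compete and erode enantiomeric purity and syn selectivity. The fallback replaces catalysis by a stoichiometric chiral boron reagent that reacts at −78 °C without acid. It sets out from 3 and 2. Allyllithium 4 would be trapped with (+)-B-methoxydiisopinocampheylborane (from (−)-alpha-pinene) and the methoxide removed with BF3·OEt2 to give (Z)-(3-methoxyallyl)diisopinocampheylborane F1. Addition of 2 at −78 °C and oxidative work-up (NaOH, H2O2) would return to the route at 8.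

**Step 10.** Proton transfer from the alpha-methoxy aldehyde to the hindered, basic aryllithium may compete with addition, causing epimerisation at C3 or beta-elimination of the silyloxy group. The fallback changes the electrophile and sets out from 11. Pinnick oxidation (NaClO2, NaH2PO4, 2-methylbut-2-ene) would give (2R,3S)-3-[2,3-bis(benzyloxy)-4-methoxyphenyl]-3-[(tert-butyldimethylsilyl)oxy]-2-methoxypropanoic acid F2. Coupling with N,O-dimethylhydroxylamine hydrochloride (EDC, HOBt, iPr2NEt) would give the Weinreb amide (2R,3S)-3-[2,3-bis(benzyloxy)-4-methoxyphenyl]-3-[(tert-butyldimethylsilyl)oxy]-N,2-dimethoxy-N-methylpropanamide F3. Acylation of aryllithium 18 with F3 would give ketone 20 directly, returning at 20 and making step 11 unnecessary. The amide is much less acidic at the alpha-carbon, and its chelated tetrahedral intermediate prevents a second addition.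

**Step 12.** Ionisation of the benzylic C2–O bond under protic acid is the main danger, because the para-methoxy and ortho-benzyloxy groups of ring B stabilise the cation. It would lead to epimerisation at C2, capture of methanol or dehydration to the enone. The fallback unmasks the two groups one after the other without a protic acid and sets out from 20. ZnBr2 and n-PrSH (CH2Cl2, 0 °C) would remove the acetal to give (2R,3S)-3-[2,3-bis(benzyloxy)-4-methoxyphenyl]-1-[3-(benzyloxy)-6-hydroxy-2,4-dimethoxyphenyl]-3-[(tert-butyldimethylsilyl)oxy]-2-methoxypropan-1-one F4. HF·pyridine in THF would then cleave the silyl ether and return to the route at 21.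

**Step 13.** The oxyphosphonium intermediate may eliminate, since C3–H is alpha to the ketone, giving a 2-methoxychalcone. It may also ionise before displacement, so that the closure is no longer stereospecific. The fallback abandons phosphorus activation in favour of a stereoconvergent acid-mediated closure and sets out from 21. Catalytic TsOH in CH2Cl2 at low temperature would generate the ring B-stabilised benzylic cation, which the neighbouring phenol should capture through a chair-like arrangement with the aryl and methoxy groups equatorial. C3 then directs C2 to the trans isomer, which is also the more stable one, and the route is rejoined at 22 with no new isolated compound.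

**Step 14.** Once the benzyl groups are gone, boron-bound phenoxides next to the C7 and C4' methyl ethers may assist their cleavage. The Lewis acid may also open the pyranone ring and scramble C2. The fallback separates the two events and removes the benzyl groups without a Lewis acid; it sets out from 22. MgI2·OEt2 (toluene, warm) would cleave only the chelated C5 methyl ether to give (2R,3R)-6-(benzyloxy)-2-[2,3-bis(benzyloxy)-4-methoxyphenyl]-5-hydroxy-3,7-dimethoxychroman-4-one F5. Hydrogenolysis (H2, Pd/C, EtOAc–MeOH) would then deliver 23.

## Further compounds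

F1 | step 3 | (Z)-(3-methoxyallyl)bis[(1S,2R,3S,5S)-2,6,6-trimethylbicyclo[3.1.1]heptan-3-yl]borane | CO/C=C\CB([C@H]1C[C@H]2C[C@@H]([C@@H]1C)C2(C)C)[C@H]1C[C@H]2C[C@@H]([C@@H]1C)C2(C)C
F2 | step 10 | (2R,3S)-3-[2,3-bis(benzyloxy)-4-methoxyphenyl]-3-[(tert-butyldimethylsilyl)oxy]-2-methoxypropanoic acid | COc1ccc([C@H](O[Si](C)(C)C(C)(C)C)[C@@H](OC)C(=O)O)c(OCc2ccccc2)c1OCc1ccccc1
F3 | step 10 | (2R,3S)-3-[2,3-bis(benzyloxy)-4-methoxyphenyl]-3-[(tert-butyldimethylsilyl)oxy]-N,2-dimethoxy-N-methylpropanamide | COc1ccc([C@H](O[Si](C)(C)C(C)(C)C)[C@@H](OC)C(=O)N(C)OC)c(OCc2ccccc2)c1OCc1ccccc1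
F4 | step 12 | (2R,3S)-3-[2,3-bis(benzyloxy)-4-methoxyphenyl]-1-[3-(benzyloxy)-6-hydroxy-2,4-dimethoxyphenyl]-3-[(tert-butyldimethylsilyl)oxy]-2-methoxypropan-1-one | Oc1cc(OC)c(OCc2ccccc2)c(OC)c1C(=O)[C@H](OC)[C@@H](O[Si](C)(C)C(C)(C)C)c1ccc(OC)c(OCc2ccccc2)c1OCc1ccccc1
F0 | step 13 | none | none
F5 | step 14 | (2R,3R)-6-(benzyloxy)-2-[2,3-bis(benzyloxy)-4-methoxyphenyl]-5-hydroxy-3,7-dimethoxychroman-4-one | COc1ccc([C@H]2Oc3cc(OC)c(OCc4ccccc4)c(O)c3C(=O)[C@@H]2OC)c(OCc2ccccc2)c1OCc1ccccc1
A1 | alternative 1 | methyl 2-(benzyloxy)-4-{(2R,3R)-2-[2,3-bis(benzyloxy)-4-methoxyphenyl]-3-methoxy-4-oxo-3,4-dihydro-2H-pyran-6-yl}-3-oxobutanoate | COc1ccc([C@H]2OC(CC(=O)C(OCc3ccccc3)C(=O)OC)=CC(=O)[C@@H]2OC)c(OCc2ccccc2)c1OCc1ccccc1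
A2 | alternative 1 | (2R,3R)-6-(benzyloxy)-2-[2,3-bis(benzyloxy)-4-methoxyphenyl]-5,7-dihydroxy-3-methoxychroman-4-one | COc1ccc([C@H]2Oc3cc(O)c(OCc4ccccc4)c(O)c3C(=O)[C@@H]2OC)c(OCc2ccccc2)c1OCc1ccccc1
A3 | alternative 2 | 6-(benzyloxy)-2-[2,3-bis(benzyloxy)-4-methoxyphenyl]-5,7-dimethoxy-4H-chromene | COc1ccc(C2=CCc3c(OC)c(OCc4ccccc4)c(OC)cc3O2)c(OCc2ccccc2)c1OCc1ccccc1
A4 | alternative 2 | (2R,3S)-trans-6-(benzyloxy)-2-[2,3-bis(benzyloxy)-4-methoxyphenyl]-5,7-dimethoxychroman-3-ol | COc1ccc([C@H]2Oc3cc(OC)c(OCc4ccccc4)c(OC)c3C[C@@H]2O)c(OCc2ccccc2)c1OCc1ccccc1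
A5 | alternative 3 | 1-[3-(benzyloxy)-2,4-dimethoxy-6-(methoxymethoxy)phenyl]-3-[2,3-bis(benzyloxy)-4-methoxyphenyl]-2-methoxypropane-1,3-dione | COc1ccc(C(=O)C(OC)C(=O)c2c(OCOC)cc(OC)c(OCc3ccccc3)c2OC)c(OCc2ccccc2)c1OCc1ccccc1
A6 | alternative 3 | (2R,3S)-syn-1-[3-(benzyloxy)-2,4-dimethoxy-6-(methoxymethoxy)phenyl]-3-[2,3-bis(benzyloxy)-4-methoxyphenyl]-3-hydroxy-2-methoxypropan-1-one | COc1ccc([C@H](O)[C@@H](OC)C(=O)c2c(OCOC)cc(OC)c(OCc3ccccc3)c2OC)c(OCc2ccccc2)c1OCc1ccccc1
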